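## Analysis of the target

Labdane numbering is used throughout: ring A is C1–C5 and C10, ring B is C5–C10, C20 is the methyl on C10, C18/C19 are the methyls on C4, C17 is the formyl carbon on C8, and C11–C16 is the side chain with C15 the ester carbon.

The target is an ent-labdane: a trans-fused decalin with five stereocentres (C3 R, C5 S, C8 R, C9 S, C10 R) and a (Z)-3-methylpent-2-enoate chain on C9. C3, C5 and C10 have the relative configuration produced by a chair–chair epoxy-polyene cyclisation, with the equatorial C3–OH on the same face as C20. The C9 side chain is equatorial and cis to C20. C8 in ring B is a tertiary carbinol whose OH is axial, 1,3-diaxial to C20, while the formyl carbon C17 is equatorial. This is the reverse of what oxidation of a C8=C17 exocyclic alkene from its open face (anti to C20) should deliver, but it is what equatorial attack of a carbon nucleophile on a C8 ketone should give. The sensitive groups are the tertiary α-hydroxy aldehyde (prone to α-ketol ring expansion under acid or base), the trisubstituted Z enoate (Z/E isomerisation, Michael addition) and the free C3 alcohol. The difficulty is the congested C8–C9–C10 triad next to a quaternary carbon, combined with the need to unveil the aldehyde last under neutral conditions. The structure therefore invites a ring-forming cascade that ends on an oxygen-bearing C8, so that C8 emerges as a ketone and C17 is added afterwards.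

## Retrosynthetic reasoning

**22 ⇒ 20 (through 21).** The formyl carbon C17 is traced back to the inner carbon of a vinyl group on C8, cleaved at C17=CH2. This is done last and under neutral, reductive work-up because the α-hydroxy aldehyde tolerates neither acid nor base. The forward ozonolysis must cleave the monosubstituted alkene and spare the conjugated C13=C14 bond.

**20 ⇒ 19.** The C8–C17 bond is cut. A vinyl-metal nucleophile adding to the C8 ketone of 19 must come from the equatorial direction, because the axial trajectory is blocked by C20. That places the new carbon equatorial and the oxygen axial, which is the configuration of the target. Cutting C8–C17 rather than C8–O is what makes this configuration accessible.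

**19 ⇒ 18 (key disconnection).** C4–C5 and C9–C10 are cut together, opening both rings to the acyclic epoxy diene 18. Its chain ends in the silyl enol ether of the C8 ketone and already carries the Z enoate. The forward cascade must close rings A and B, set C5, C10 and C9 from the single epoxide stereocentre C3, and release C8 as a ketone. Terminating on a methyl-bearing alkene would leave C8 as an sp2 carbon whose oxygenation face is wrong, which is why the cut is made with the oxygen already on C8.

**18 ⇒ 12 + 15.** C8–C9 and C11–C12 are cut in one three-component operation. A vinyl anion supplies C9 and C11 to acylsilane 12; Brook rearrangement turns C11 into a nucleophile (a homoenolate, polarity reversal), which is alkylated by allylic bromide 15. This gives the enol ether regio- and stereodefined, which enolisation of an unsymmetrical dialkyl ketone could not.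

**12 ⇒ 10 + 5.** C6–C7 is cut: the enolate of acetylsilane 10 (through 11) is alkylated with allylic bromide 5.

**5 ⇒ 3 ⇒ 2 ⇒ 1.** Bromide 5 comes from alcohol 3 (through mesylate 4), and 3 from acetate 2. The C3 stereocentre is introduced by Shi epoxidation of the distal alkene of geranyl acetate 1, whose E alkene becomes C5=C10.

**15 ⇒ 13 (through 14).** The Z geometry of C13=C14 is taken from a ring: butenolide 13 already holds C12 and C15 cis, so opening it at the allylic C–O bond gives 15 without an olefination.

**10 ⇒ 6 + 7 (through 8 and 9).** The acylsilane is assembled from vinyl ether 6, used as a masked acetyl anion, and chlorosilane 7.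

## Alternatives that were turned down

**Alternative 1:** the textbook route. Disconnection: C4–C5 and C9–C10 of the full C20 skeleton, with C17 carried as the methyl branch of an all-carbon polyene and C8–O made afterwards. Forward key step: radical bicyclisation of epoxy polyene A1 with Cp2TiCl (trivalent titanium), ending by loss of hydrogen from C17 to give the exocyclic alkene A2; OsO4 dihydroxylation of C8=C17 and oxidation of the primary alcohol would follow. Turned down because:
- Oxidants should approach the C8=C17 bond of A2 from the equatorial side, anti to the axial C20, giving triol A3 with the C8 oxygen equatorial — the C8 epimer of what is needed.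
- Correcting this means excising C17 by ozonolysis and adding it back, two extra steps for a carbon the cascade need not have carried.
- The C8 radical sits five atoms from the enoate β-carbon C13, so a 5-exo conjugate addition can compete with termination.

It is kept only as the fallback for the key step.

**Alternative 2:** Robinson annulation. Disconnection: C1–C10 and C4–C5 (Michael addition, then aldol condensation), leading to the bicyclic enedione A4 from a cyclic 1,3-diketone and a vinyl ketone under proline catalysis. Turned down because:
- The annulation sets only C10. The gem-dimethyl group, the trans ring fusion at C5, the C3 alcohol, the C9 chain and the C8 carbinol would each need separate operations.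
- The saturated carbonyl of A4 sits on C9, where the target needs a carbon chain, and not on C8, so a 1,2-carbonyl transposition is required.
- The sequence would be well over twice as long and would need protecting groups.

**Alternative 3:** ring B closed last. Disconnection: C8–C9, by intramolecular Sakurai addition of the allylsilane of monocyclic keto acetal A5 to its C8 ketone, which would set C8 and C9 with C17 already in place. Turned down because:
- A5 contains ring A with the quaternary C10 and the trans C5 centre, which must be built stepwise without a cascade; reaching A5 costs more than the whole chosen route.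
- A Lewis acid ionises the dimethyl acetal at C17 more easily than it activates the hindered ketone, so the allylsilane would attack C17 and close a seven-membered ring.
- The chair preference of the bulky acetal at C8 gives no clear bias for the axial OH.

Key step: step 8

## Route

**Step 1**
Reactants: 1 geranyl acetate
Product: 2 (R)-6,7-epoxygeranyl acetate
Conditions: 1,2:4,5-di-O-isopropylidene-β-D-erythro-2,3-hexodiulo-2,6-pyranose (0.3 equiv), Oxone (2KHSO5·KHSO4·K2SO4), K2CO3, Bu4NHSO4, Na2B4O7/Na2EDTA buffer, MeCN–CH2(OMe)2–H2O, 0 °C
Reagents that add atoms: potassium peroxymonosulfate, [K+].[O-]S(=O)(=O)OO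
Why: Shi epoxidation; the chiral dioxirane should react at the electron-rich distal trisubstituted alkene and leave the alkene deactivated by the allylic acetate, and the spiro transition state of the D-fructose-derived ketone should give the R epoxide carbon that becomes C3.

**Step 2**
Reactants: 2 (R)-6,7-epoxygeranyl acetate
Product: 3 (R)-6,7-epoxygeraniol
Conditions: K2CO3 (cat.), MeOH, 0 °C → rt
Reagents that add atoms: none
Why: Transesterification of the acetate with methanol; the trisubstituted epoxide should be inert to methoxide at this temperature.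

**Step 3**
Reactants: 3 (R)-6,7-epoxygeraniol
Product: 5 (R)-6,7-epoxygeranyl bromide, via (R)-6,7-epoxygeranyl methanesulfonate 4 (not isolated)
Conditions: MsCl, Et3N, THF, −40 °C; then LiBr, THF, −40 → 0 °C
Reagents that add atoms: methanesulfonyl chloride, CS(=O)(=O)Cl (atoms of 4); lithium bromide, [Li+].[Br-] (bromine of 5)
Why: Mesylation followed by SN2 displacement with bromide under non-acidic, cold conditions, so the epoxide and the E alkene should survive; the bromide is used without storage.

**Step 4**
Reactants: 6 ethyl vinyl ether; 7 tert-butyl(chloro)dimethylsilane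
Product: 10 acetyl(tert-butyl)dimethylsilane, via (1-ethoxyvinyl)lithium 8 (not isolated), via tert-butyl(1-ethoxyvinyl)dimethylsilane 9 (not isolated)
Conditions: t-BuLi, THF, −78 → 0 °C; then 7, −78 °C → rt; then 1 M HCl, acetone, rt
Reagents that add atoms: tert-butyllithium, [Li]C(C)(C)C (lithium of 8); water, O (carbonyl oxygen of 10)
Why: α-Lithiation of the vinyl ether gives a masked acetyl anion, which is silylated; hydrolysis of the α-silyl enol ether then gives the acylsilane, a standard acylsilane synthesis.

**Step 5**
Reactants: 10 acetyl(tert-butyl)dimethylsilane; 5 (R)-6,7-epoxygeranyl bromide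
Product: 12 (4E)-1-[tert-butyl(dimethyl)silyl]-7-[(2R)-3,3-dimethyloxiran-2-yl]-5-methylhept-4-en-1-one, via lithium enolate 11 (not isolated)
Conditions: LiN(iPr)2, THF, −78 °C; then 5, DMPU, −78 → −20 °C
Reagents that add atoms: lithium diisopropylamide, [Li]N(C(C)C)C(C)C (lithium of 11)
Why: Kinetic enolate alkylation (SN2) at the primary allylic bromide forms C6–C7; the acylsilane has only one enolisable side, and the epoxide should not react with the enolate at low temperature.

**Step 6**
Reactants: 13 4-methylfuran-2(5H)-one
Product: 15 methyl (Z)-4-bromo-3-methylbut-2-enoate, via (Z)-4-bromo-3-methylbut-2-enoic acid 14 (not isolated)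
Conditions: HBr (gas), MeOH, 0 °C → rt
Reagents that add atoms: hydrogen bromide, Br; methanol, CO
Why: Acid-mediated alkyl–oxygen cleavage of the lactone by bromide at the allylic CH2, then Fischer esterification (the reaction type that converts butyrolactone into 4-bromobutanoate esters); the Z geometry is inherited from the ring and should be kept at low temperature.

**Step 7**
Reactants: 12 (4E)-1-[tert-butyl(dimethyl)silyl]-7-[(2R)-3,3-dimethyloxiran-2-yl]-5-methylhept-4-en-1-one; 15 methyl (Z)-4-bromo-3-methylbut-2-enoate
Product: 18 methyl (2Z,6Z,10E)-7-{[tert-butyl(dimethyl)silyl]oxy}-13-[(2R)-3,3-dimethyloxiran-2-yl]-3,11-dimethyltrideca-2,6,10-trienoate, via lithium α-silyl allyl alkoxide 16 (not isolated), via siloxyallyllithium 17 (not isolated)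
Conditions: CH2=CHLi (from Bu3SnCH=CH2 and n-BuLi), Et2O, −78 °C; then THF, −78 → −30 °C; then 15, −78 °C
Reagents that add atoms: vinyllithium, [Li]C=C
Why: 1,2-Addition to the acylsilane, Brook rearrangement (carbon-to-oxygen silyl shift) to the chelated siloxyallyl anion, and alkylation at its terminal carbon by the allylic bromide form C8–C9 and C11–C12 in one flask; the chelated anion should give the Z enol ether regiospecifically, and the Z enoate of 15 is not touched.

**Step 8**
Reactants: 18 methyl (2Z,6Z,10E)-7-{[tert-butyl(dimethyl)silyl]oxy}-13-[(2R)-3,3-dimethyloxiran-2-yl]-3,11-dimethyltrideca-2,6,10-trienoate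
Product: 19 methyl (2Z)-5-[(1S,4aS,6R,8aR)-6-hydroxy-5,5,8a-trimethyl-2-oxodecahydronaphthalen-1-yl]-3-methylpent-2-enoate
Conditions: MeAlCl2, CH2Cl2, −94 → −78 °C; then aq. HF, MeCN, 23 °C
Reagents that add atoms: none
Why: MeAlCl2 binds the epoxide oxygen and the C4–O bond ionises as C5 of the C5=C10 alkene attacks C4; the tertiary C10 cation is then captured by C9 of the silyl enol ether, and the silyloxycarbenium ion at C8 loses its silyl group to leave the ketone. The closest known reaction type is the Lewis-acid epoxy-polyene cyclisation terminated by a silyl enol ether. Ring A closes in a 6-endo mode (anti opening of the epoxide at its tertiary carbon by the alkene, chair), and ring B closes 6-endo-trig onto the enol ether, also in a chair. C3 is the epoxide carbon and keeps its R configuration because its C–O bond is never broken. C5 and C10 follow from antiperiplanar addition across the E C5=C10 alkene in the chair–chair array, which gives the trans ring fusion with C20 on the face of the C3 oxygen. C9 is set by the Z enol ether geometry (C11 equatorial) and is in any case the thermodynamic epimer next to the new ketone. The step needs bicyclisation to outrun proton loss at C10 and hydride shift at the activated epoxide: the enol ether is the most nucleophilic π bond of 18 and its carbon C9 closes a six-membered ring on C10, while the conjugated enoate is deactivated and should stay out. The HF treatment returns any silyl group that has moved to the C3 oxygen, so one product is expected.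

**Step 9**
Reactants: 19 methyl (2Z)-5-[(1S,4aS,6R,8aR)-6-hydroxy-5,5,8a-trimethyl-2-oxodecahydronaphthalen-1-yl]-3-methylpent-2-enoate
Product: 20 methyl (2Z)-5-[(1S,2S,4aS,6R,8aR)-2-ethenyl-2,6-dihydroxy-5,5,8a-trimethyldecahydronaphthalen-1-yl]-3-methylpent-2-enoate
Conditions: CH2=CHMgBr (excess), CeCl3, THF, −78 → 0 °C
Reagents that add atoms: vinylmagnesium bromide, C=C[Mg]Br
Why: Organocerium 1,2-addition to the ketone; the axial trajectory is blocked by the 1,3-diaxial C20, so the vinyl group should enter equatorially and the new C8–OH should be axial, as in the target. CeCl3 should suppress enolisation and attack on the ester; one equivalent of reagent is consumed by the C3 hydroxyl.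

**Step 10**
Reactants: 20 methyl (2Z)-5-[(1S,2S,4aS,6R,8aR)-2-ethenyl-2,6-dihydroxy-5,5,8a-trimethyldecahydronaphthalen-1-yl]-3-methylpent-2-enoate
Product: 22 methyl (2Z)-5-[(1S,2R,4aS,6R,8aR)-2-formyl-2,6-dihydroxy-5,5,8a-trimethyldecahydronaphthalen-1-yl]-3-methylpent-2-enoate, via secondary ozonide 21 (not isolated)
Conditions: O3, CH2Cl2, −78 °C (Sudan Red 7B end point); then Me2S, −78 °C → rt
Reagents that add atoms: ozone, [O-][O+]=O
Why: Ozonolysis; the isolated monosubstituted vinyl group should react faster than the conjugated, β,β-disubstituted enoate, and the dye marks the end point. Reductive work-up under neutral conditions should release the tertiary α-hydroxy aldehyde without α-ketol rearrangement; C8 is not touched.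

## Compound list

1 | geranyl acetate, (2E)-3,7-dimethylocta-2,6-dien-1-yl acetate | CC(=O)OC/C=C(\C)CCC=C(C)C | starting material
2 | (R)-6,7-epoxygeranyl acetate, (2E)-5-[(2R)-3,3-dimethyloxiran-2-yl]-3-methylpent-2-en-1-yl acetate | CC(=O)OC/C=C(\C)CC[C@H]1OC1(C)C | intermediate
3 | (R)-6,7-epoxygeraniol, (2E)-5-[(2R)-3,3-dimethyloxiran-2-yl]-3-methylpent-2-en-1-ol | OC/C=C(\C)CC[C@H]1OC1(C)C | intermediate
4 | (R)-6,7-epoxygeranyl methanesulfonate | CS(=O)(=O)OC/C=C(\C)CC[C@H]1OC1(C)C | intermediate
5 | (R)-6,7-epoxygeranyl bromide, (2E)-1-bromo-5-[(2R)-3,3-dimethyloxiran-2-yl]-3-methylpent-2-ene | BrC/C=C(\C)CC[C@H]1OC1(C)C | intermediate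
6 | ethyl vinyl ether | C=COCC | starting material
7 | tert-butyl(chloro)dimethylsilane | CC(C)(C)[Si](C)(C)Cl | starting material
8 | (1-ethoxyvinyl)lithium | [Li]C(=C)OCC | intermediate
9 | tert-butyl(1-ethoxyvinyl)dimethylsilane | C=C(OCC)[Si](C)(C)C(C)(C)C | intermediate
10 | acetyl(tert-butyl)dimethylsilane, 1-[tert-butyl(dimethyl)silyl]ethan-1-one | CC(=O)[Si](C)(C)C(C)(C)C | intermediate
11 | lithium enolate of 10, lithium 1-[tert-butyl(dimethyl)silyl]ethenolate | C=C(O[Li])[Si](C)(C)C(C)(C)C | intermediate
12 | (4E)-1-[tert-butyl(dimethyl)silyl]-7-[(2R)-3,3-dimethyloxiran-2-yl]-5-methylhept-4-en-1-one | CC(C)(C)[Si](C)(C)C(=O)CC/C=C(\C)CC[C@H]1OC1(C)C | intermediate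
13 | 4-methylfuran-2(5H)-one | CC1=CC(=O)OC1 | starting material
14 | (Z)-4-bromo-3-methylbut-2-enoic acid | OC(=O)/C=C(/C)CBr | intermediate
15 | methyl (Z)-4-bromo-3-methylbut-2-enoate | COC(=O)/C=C(/C)CBr | intermediate
16 | lithium (6E)-3-[tert-butyl(dimethyl)silyl]-9-[(2R)-3,3-dimethyloxiran-2-yl]-7-methylnona-1,6-dien-3-olate (both carbinol epimers) | [Li]OC(C=C)([Si](C)(C)C(C)(C)C)CC/C=C(\C)CC[C@H]1OC1(C)C | intermediate
17 | siloxyallyllithium, [(2Z,6E)-3-{[tert-butyl(dimethyl)silyl]oxy}-9-[(2R)-3,3-dimethyloxiran-2-yl]-7-methylnona-2,6-dien-1-yl]lithium | [Li]C/C=C(\O[Si](C)(C)C(C)(C)C)CC/C=C(\C)CC[C@H]1OC1(C)C | intermediate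
18 | methyl (2Z,6Z,10E)-7-{[tert-butyl(dimethyl)silyl]oxy}-13-[(2R)-3,3-dimethyloxiran-2-yl]-3,11-dimethyltrideca-2,6,10-trienoate | COC(=O)/C=C(/C)CC/C=C(\O[Si](C)(C)C(C)(C)C)CC/C=C(\C)CC[C@H]1OC1(C)C | intermediate
19 | methyl (2Z)-5-[(1S,4aS,6R,8aR)-6-hydroxy-5,5,8a-trimethyl-2-oxodecahydronaphthalen-1-yl]-3-methylpent-2-enoate (trans-decalin, C8 ketone, equatorial C3–OH, equatorial C9 chain) | COC(=O)/C=C(/C)CC[C@H]1[C@]2(C)CC[C@@H](O)C(C)(C)[C@H]2CCC1=O | intermediate
20 | methyl (2Z)-5-[(1S,2S,4aS,6R,8aR)-2-ethenyl-2,6-dihydroxy-5,5,8a-trimethyldecahydronaphthalen-1-yl]-3-methylpent-2-enoate (C8–OH axial, cis to C20; vinyl equatorial) | COC(=O)/C=C(/C)CC[C@H]1[C@]2(C)CC[C@@H](O)C(C)(C)[C@H]2CC[C@]1(O)C=C | intermediate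
21 | secondary ozonide of 20, 1,2,4-trioxolan-3-yl group on C8 (both epimers at the trioxolane carbon) | COC(=O)/C=C(/C)CC[C@H]1[C@]2(C)CC[C@@H](O)C(C)(C)[C@H]2CC[C@]1(O)C3OCOO3 | intermediate
22 | methyl (2Z)-5-[(1S,2R,4aS,6R,8aR)-2-formyl-2,6-dihydroxy-5,5,8a-trimethyldecahydronaphthalen-1-yl]-3-methylpent-2-enoate (CNP0135080.1) | COC(=O)/C=C(/C)CC[C@H]1[C@]2(C)CC[C@@H](O)C(C)(C)[C@H]2CC[C@]1(O)C=O | target

## Step count and least certain steps

Total step count: 10. Longest linear sequence: 8 steps (steps 1, 2, 3, 5, 7, 8, 9, 10); steps 4 and 6 are side branches. No protecting groups are used.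

**Step 8 (key step).** The cascade may be interrupted: the C10 cation can lose a proton after ring A has closed, the activated epoxide can undergo a 1,2-hydride shift to a ketone before ring A closes, or the enol ether can be protodesilylated before C9 attacks. The C9–C10 bond joins a tertiary cation to a carbon that becomes part of a congested triad, so ring B closure is the slow event. The fallback sets out from 18 and returns at 19, changing both the mechanism and the terminator. Fluoride-induced triflation of the silyl enol ether (CsF, PhNTf2) should give the enol triflate F1 with the Z geometry retained. Negishi methylation (MeZnCl, Pd(PPh3)4, zerovalent palladium) should give the all-carbon epoxy polyene F2 with the natural E alkene. Radical bicyclisation with Cp2TiCl (trivalent titanium, from Cp2TiCl2 and Mn powder) should give the exocyclic alkene F3. Ozonolysis of its 1,1-disubstituted alkene (O3; Me2S) excises C17 and should return ketone 19.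

**Step 7.** The siloxyallyl anion may add to the ester carbonyl of 15 or deprotonate its acidic CH2Br group instead of displacing bromide, and some alkylation at the carbon next to oxygen is possible. The fallback sets out from 12 and returns at 19, carrying the ester as a vinyl iodide through the cascade. Copper-catalysed addition of MeMgBr to propargyl alcohol followed by iodination should give (Z)-3-iodo-2-methylprop-2-en-1-ol F4, and PBr3 should convert it into (Z)-3-bromo-1-iodo-2-methylprop-1-ene F5. The same Brook sequence on 12 with F5 as electrophile should give the iodovinyl silyl enol ether F6. MeAlCl2 cyclisation as in step 8 should give the iodovinyl hydroxy ketone F7. Methoxycarbonylation with retention of geometry (Pd(PPh3)2Cl2, a divalent palladium precatalyst; CO, MeOH, Et3N) should return 19.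

**Step 5.** The acylsilane enolate may undergo O-alkylation, self-condensation or SN2′ attack on the allylic bromide instead of clean C-alkylation. The fallback sets out from 10 and returns at 12, using an aza-enolate. Condensation of 10 with cyclohexylamine (molecular sieves) should give the N-cyclohexyl imine F8. Deprotonation with LiN(iPr)2 and alkylation with 5 should give the alkylated imine F9. Buffered hydrolysis (AcOH/NaOAc, aqueous THF) should return 12 without opening the epoxide.

**Step 9.** The hindered ketone may be enolised toward C7, or the reagent may add to the ester; poor facial selectivity is the less likely failure. The fallback sets out from 19 and returns at 22, using a carbon nucleophile that is inert to esters. Corey–Chaykovsky methylene transfer (Me3SI, KN(SiMe3)2, THF) should deliver CH2 equatorially and give the spiro-epoxide F10 with the oxygen axial. Opening at the primary carbon with CsOAc in DMF should give the primary acetate F11. K2CO3 in MeOH should give the triol F12. Selective oxidation of the primary alcohol (TEMPO, 2,2,6,6-tetramethylpiperidin-1-oxyl, with PhI(OAc)2) should give 22.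

**Step 10.** Over-oxidation may occur: ozone can attack the enoate, or the ozonide can fragment abnormally with loss of C17, which would return ketone 19. The fallback sets out from 19 and returns at 22 without any alkene cleavage. Addition of (isopropoxydimethylsilyl)methylmagnesium chloride with CeCl3, again from the equatorial side, should give the β-hydroxysilane F13. Tamao–Fleming oxidation (H2O2, KF, KHCO3) should give the triol F12. Oxidation of the primary alcohol with TEMPO and PhI(OAc)2 should give 22.

## Further compounds

F1 | step 8 | methyl (2Z,6Z,10E)-13-[(2R)-3,3-dimethyloxiran-2-yl]-3,11-dimethyl-7-(trifluoromethylsulfonyloxy)trideca-2,6,10-trienoate | COC(=O)/C=C(/C)CC/C=C(\OS(=O)(=O)C(F)(F)F)CC/C=C(\C)CC[C@H]1OC1(C)C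
F2 | step 8 | methyl (2Z,6E,10E)-13-[(2R)-3,3-dimethyloxiran-2-yl]-3,7,11-trimethyltrideca-2,6,10-trienoate | COC(=O)/C=C(/C)CC/C=C(\C)CC/C=C(\C)CC[C@H]1OC1(C)C
F3 | step 8 | methyl (2Z)-3-methyl-5-[6-hydroxy-5,5,8a-trimethyl-2-methylidenedecahydronaphthalen-1-yl]pent-2-enoate, ring configurations as in 19 (exocyclic C8=C17 alkene) | COC(=O)/C=C(/C)CC[C@H]1[C@]2(C)CC[C@@H](O)C(C)(C)[C@H]2CCC1=C
F4 | step 7 | (Z)-3-iodo-2-methylprop-2-en-1-ol | I/C=C(/C)CO
F5 | step 7 | (Z)-3-bromo-1-iodo-2-methylprop-1-ene | I/C=C(/C)CBr
F6 | step 7 | tert-butyl{[(1Z,5Z,9E)-12-[(2R)-3,3-dimethyloxiran-2-yl]-1-iodo-2,10-dimethyldodeca-1,5,9-trien-6-yl]oxy}dimethylsilane | I/C=C(/C)CC/C=C(\O[Si](C)(C)C(C)(C)C)CC/C=C(\C)CC[C@H]1OC1(C)C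
F7 | step 7 | (1S,4aS,6R,8aR)-6-hydroxy-1-[(3Z)-4-iodo-3-methylbut-3-en-1-yl]-5,5,8a-trimethyloctahydronaphthalen-2(1H)-one | I/C=C(/C)CC[C@H]1[C@]2(C)CC[C@@H](O)C(C)(C)[C@H]2CCC1=O
F8 | step 5 | N-cyclohexyl-1-[tert-butyl(dimethyl)silyl]ethan-1-imine | CC(=NC1CCCCC1)[Si](C)(C)C(C)(C)C
F9 | step 5 | N-cyclohexyl imine of 12, (4E)-1-[tert-butyl(dimethyl)silyl]-N-cyclohexyl-7-[(2R)-3,3-dimethyloxiran-2-yl]-5-methylhept-4-en-1-imine | CC(C)(C)[Si](C)(C)C(=NC1CCCCC1)CC/C=C(\C)CC[C@H]1OC1(C)C
F10 | step 9 | spiro-epoxide of 19 at C8 (epoxide oxygen axial and cis to C20, CH2 equatorial), ring configurations as in 19 | COC(=O)/C=C(/C)CC[C@H]1[C@]2(C)CC[C@@H](O)C(C)(C)[C@H]2CC[C@]13CO3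
F11 | step 9 | methyl (2Z)-5-[2-(acetoxymethyl)-2,6-dihydroxy-5,5,8a-trimethyldecahydronaphthalen-1-yl]-3-methylpent-2-enoate, configurations as in 22 | COC(=O)/C=C(/C)CC[C@H]1[C@]2(C)CC[C@@H](O)C(C)(C)[C@H]2CC[C@]1(O)COC(C)=O
F12 | step 9 | methyl (2Z)-5-[2,6-dihydroxy-2-(hydroxymethyl)-5,5,8a-trimethyldecahydronaphthalen-1-yl]-3-methylpent-2-enoate, configurations as in 22 | COC(=O)/C=C(/C)CC[C@H]1[C@]2(C)CC[C@@H](O)C(C)(C)[C@H]2CC[C@]1(O)CO
F13 | step 10 | methyl (2Z)-5-[2,6-dihydroxy-2-{[isopropoxy(dimethyl)silyl]methyl}-5,5,8a-trimethyldecahydronaphthalen-1-yl]-3-methylpent-2-enoate, configurations as in 22 | COC(=O)/C=C(/C)CC[C@H]1[C@]2(C)CC[C@@H](O)C(C)(C)[C@H]2CC[C@]1(O)C[Si](C)(C)OC(C)C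
A1 | alternative 1 | methyl (2Z,6E,10E)-13-[(2R)-3,3-dimethyloxiran-2-yl]-3,7,11-trimethyltrideca-2,6,10-trienoate | COC(=O)/C=C(/C)CC/C=C(\C)CC/C=C(\C)CC[C@H]1OC1(C)C
A2 | alternative 1 | exocyclic C8=C17 alkene, methyl (2Z)-3-methyl-5-[6-hydroxy-5,5,8a-trimethyl-2-methylidenedecahydronaphthalen-1-yl]pent-2-enoate, ring configurations as in 19 | COC(=O)/C=C(/C)CC[C@H]1[C@]2(C)CC[C@@H](O)C(C)(C)[C@H]2CCC1=C
A3 | alternative 1 | C8 epimer of triol F12 (C8–OH equatorial and trans to C20, CH2OH axial) | COC(=O)/C=C(/C)CC[C@H]1[C@]2(C)CC[C@@H](O)C(C)(C)[C@H]2CC[C@@]1(O)CO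
A4 | alternative 2 | (R)-8a-methyl-3,4,8,8a-tetrahydronaphthalene-1,6(2H,7H)-dione | C[C@@]12CCC(=O)C=C1CCCC2=O
A5 | alternative 3 | monocyclic ring A keto acetal with (E)-allylsilane on C10: 4-[3-hydroxy-2,2,6-trimethyl-6-[(1E)-3-(trimethylsilyl)prop-1-en-1-yl]cyclohexyl]-1,1-dimethoxybutan-2-one, ring configurations as in 22 | COC(OC)C(=O)CC[C@@H]1C(C)(C)[C@H](O)CC[C@@]1(C)/C=C/C[Si](C)(C)C
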